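How far does a racemate get when the solid reagent that feeds it is charged short?

| setting | gamma | eta | flask |
|---|---|---|---|
| left-handed substrate | 0.65 M | 0.98 M | 1.3 M |
| right-handed substrate | 0.65 M | 0.98 M | 1.3 M |
| solid reagent | 1.04 M | 1.04 M | 1.04 M |
| free catalyst | 0.65 mM | 0.65 mM | 0.65 mM |
| added ligand | 0.65 mM | 0.65 mM | 0.65 mM |
| remark | run made earlier | run made earlier |  |
| time |  |  | 12 min |

- gamma (time / min: left-handed substrate / %, right-handed substrate / %, left-handed product / %): 1.00: 48.2, 50.4, 2.2; 3.00: 39.2, 49.2, 10.8; 6.00: 25.5, 49.3, 25.9; 8.00: 16.0, 49.0, 32.7; 12.0: 7.1, 48.4, 42.4
- eta (time / min: left-handed substrate / %, right-handed substrate / %, left-handed product / %): 1.00: 48.9, 49.3, 1.8; 3.00: 42.0, 50.3, 9.2; 6.00: 29.1, 49.0, 20.5; 8.00: 22.7, 50.4, 27.1; 12.0: 12.8, 49.1, 37.4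

(standard deviation of a reading: 0.5 percentage points)

- part of the left-handed substrate and right-handed substrate charged together that has reacted at 12 min
- excess of left-handed product over right-handed product in the product at 12 min
- excess of right-handed substrate over left-handed substrate among what is left of the two at 12 min

- free catalyst is single-handed; left-handed substrate and right-handed substrate are mirror images of each other, charged as a racemate, each of them at the stated concentration
- given per volume of solution although it is solid: solid reagent
- steps under discussion: free catalyst + right-handed substrate <-> catalyst intermediate B; free catalyst + left-handed substrate <-> catalyst intermediate A; solid reagent <-> partner; partner + catalyst intermediate A -> free catalyst + left-handed product; free catalyst + added ligand <-> idle complex; partner + catalyst intermediate B -> free catalyst + right-handed product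
- at the start none of the solid reagent is in solution
- an excess is the difference of the two amounts in percent of their sum
- an excess is below zero if the other one leads

I kept a ledger of the solid reagent. At 1.04 M it was charged below the 1.3 M of left-handed substrate, so it was the limiting reagent for left-handed product; once dissolved, it is the partner. Right-handed substrate read 48.4 % in gamma and 49.1 % in eta at 12.0 min, so I booked nothing to right-handed product.

The spending rate r, left-handed product made per minute averaged over the run, was 0.0459 M/min in gamma and 0.0611 M/min in eta. Carried on in a straight line with the substrate charge, it gave an estimate of 0.0758 M/min for the flask. At that rate I reckoned 13.7 min to spend the flask's solid charge: this is the solid life t_s, the solid charge divided by r. It is longer than the 12 min asked, so my books closed with some of the charge unspent.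

| Entry in the flask | Amount |
|---|---|
| Solid reagent charged | 1.04 M |
| To left-handed product, r times 12 min | 0.909 M |
| To right-handed product | none booked |
| Unspent, as solid or partner | 0.131 M |

That made my c 35.0 %, higher than the forecast's 33 %. The forecast gave c between 28.5 % and 36.5 %, eP 95 % and eS 47 %, starting from “Right-handed substrate barely reacts”.

The flask gave c 32.3 %, eP 97.3 % and eS 46.4 %.

    free catalyst + right-handed substrate ⇌ catalyst intermediate B (K = 2.10 /M, k = 2100 /M/min)
    free catalyst + left-handed substrate ⇌ catalyst intermediate A (K = 8.80 /M, k = 1800 /M/min)
    solid reagent ⇌ partner, rate k3*(cs3 - [partner]) while solid is left; crystals form when [partner] > cs3 (solubility = 0.990 M, k = 0.180 /min)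
    partner + catalyst intermediate A → free catalyst + left-handed product (k = 1100 /M/min)
    free catalyst + added ligand ⇌ idle complex, settled at all times (K = 3100 /M)
    partner + catalyst intermediate B → free catalyst + right-handed product (k = 15.0 /M/min)

The flask spent 0.840 M of its solid charge in 12 min, a solid life of 14.9 min against my 13.7 min, and 19 % of the charge remained at the end as dissolved partner, with solid reagent at 0 %. In the flask, half of the dissolving up to 12 min was done by 3.59 min, earlier than half of the reaction of free catalyst with left-handed substrate up to then, at 5.79 min, and partner stood at 0.368 M after 6.00 min and 0.200 M after 12.0 min. For a neighbour flask, the same but with 0.62 M of solid reagent, the flask's r gives a solid life of 8.18 min, shorter than 12 min, so I expected c at that time near the whole charge spent, 23.8 %. The neighbour flask computed 22.8 %, with 0.0279 M partner left.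

The readings are calculated from invented constants, and the scatter is random.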